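(The runs stem from a simulated flask from invented constants, and the scatter is random.)

Read the runs late: from 20.0 h in winter and from 20.0 h in dusk, the substrate readings stop falling beyond their scatter.

the same everywhere: substrate 20 mM

| flask | catalyst | remark | time |
|---|---|---|---|
| winter | 2.8 mM | run made earlier |  |
| dusk | 4.4 mM | run made earlier |  |
| flask | 2.0 mM |  | 2.0 d |

| run | time / h | target / % | isomer of the product A / % | substrate / % |
|---|---|---|---|---|
| winter | 4.00 | 13 | 22 | 50 |
| winter | 8.00 | 16 | 32 | 30 |
| winter | 12.0 | 13 | 37 | 22 |
| winter | 15.0 | 17 | 36 | 20 |
| winter | 20.0 | 14 | 36 | 15 |
| winter | 25.0 | 11 | 34 | 19 |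
| winter | 30.0 | 16 | 30 | 18 |
| dusk | 2.50 | 7 | 22 | 53 |
| dusk | 4.00 | 11 | 33 | 41 |
| dusk | 5.00 | 11 | 33 | 32 |
| dusk | 8.00 | 15 | 40 | 25 |
| dusk | 12.0 | 12 | 37 | 19 |
| dusk | 20.0 | 10 | 38 | 18 |
| dusk | 30.0 | 11 | 31 | 15 |

(each reading ± 1.5 percentage points)

- on the list of suspects stand: isomer of the product B + catalyst <-> substrate + catalyst; catalyst + target -> catalyst + over-reaction product; isomer of the product A + catalyst <-> isomer of the product B + catalyst; target + catalyst <-> isomer of the product A + catalyst; substrate <-> target

* share of target in target plus isomer of the product A at 15 min
* share of target in target plus isomer of the product A at 3.0 h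
* share of target in target plus isomer of the product A at 2.0 d
* which of target and isomer of the product A there is more of at 2.0 d

Follow one molecule into target. It arrives by substrate <-> target, which needs no catalyst. It leaves by the way back, by target + catalyst <-> isomer of the product A, or by catalyst + target -> over-reaction product, and the last two need catalyst, so the fork tilts with catalyst. In a quasi-steady state, then, assume the late odds w (isomer of the product A per target, summed over the late readings) run straight in the catalyst charge c: w = α + βc. Here β is the odds slope, the odds gained per mM of catalyst, and α is the odds at no catalyst.

Which readings matter? The flask lies outside both runs, so winter's odds enter with weight 1.50 and dusk's against it with 0.500. One winter target reading off by the scatter moves the flask's odds by 0.134. One dusk isomer reading off by as much moves them by 0.0357. Substrate readings enter no term. One dusk target reading off by as much moves them by 0.117, more than a dusk isomer reading does. Every reading has the same scatter, so the target readings are the ones to doubt first.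

The readings give odds of 2.44 in winter and 3.29 in dusk. That makes β = 0.529 /mM and α = 0.957. This flask then has odds 2.02, a late share of 33.2%, and isomer of the product A ahead.

The forecast says 82%, 42%, 32% and isomer of the product A ahead: “Late on, target and isomer A equilibrate with a slight feed bias”.

The flask gives 81.5%, 43.0%, 33.1%, and isomer of the product A ahead, 28.1% against 13.9% of target.

    isomer of the product B + catalyst ⇌ substrate + catalyst, rate k1*[catalyst]*[isomer of the product B] forward; the back reaction follows from the equilibrium constant (k = 70.0 /M/h)
    catalyst + target → catalyst + over-reaction product (k = 20.0 /M/h)
    isomer of the product A + catalyst ⇌ isomer of the product B + catalyst, rate k3*[catalyst]*[isomer of the product A] forward; the back reaction follows from the equilibrium constant (K = 0.510, k = 180 /M/h)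
    target + catalyst ⇌ isomer of the product A + catalyst, rate k4*[catalyst]*[target] forward; the back reaction follows from the equilibrium constant (K = 0.820, k = 2.40 /M/h)
    substrate ⇌ target (K = 2.10, k = 0.0440 /h)

On this flask's share at 3.0 h, the step isomer of the product A + catalyst <-> isomer of the product B + catalyst, both ways, has the largest single effect: without it the share stands at 99.2% instead of 43.0%. Catalyst + target -> over-reaction product is part of why isomer of the product A leads this flask: the same flask run without that step stands at 51.1% instead of 33.1%, with target ahead. Strip βc from this flask's odds and the line gives 51.1%. In the flask with 1.2 mM of catalyst, the line gives odds of 1.59 and a share of 38.6%, and that flask stands at 39.8%.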